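## Retrosynthetic overview

1. Numbering as a 1-benzoxepine: O1, C2 (=CHBr), C3(Me)/C4(H) oxirane, C5, C5a, C6(Me2), C7(Br), C8, C9, C9a(Me). The last disconnection cuts O1–C2 and C3–C4 (with the oxirane C3–O) together: a domino alkoxide / allenylsulfonium / aldehyde annulation of a bicyclic C11 lactol with a C4 bromoalkynyl sulfonium salt.
2. Enabling feature: in the oxepane, ring oxygen O1, enol-ether carbon C2, oxirane carbon C3 and oxirane carbon C4 are contiguous. O1–C2–C3 is therefore a 2-alkoxyallyl unit whose C3 can be a sulfonium-ylide carbon and C4 an aldehyde carbon. C4 lies three carbons (C5, C5a, C9a) from O1, so the C11 remainder is a γ-hydroxy aldehyde, i.e. the five-membered lactol of the homogeranic acid bromolactone.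
3. Lactol ⇐ DIBAL-H ⇐ trans-fused bromo-γ-lactone ⇐ catalytic enantioselective bromonium polyene cyclisation of (E)-homogeranic acid (sets C5a, C7, C9a).
4. Sulfonium salt ⇐ but-3-yn-2-ol (alkyne C–H bromination, then triflation / Me2S).
5. Ring order: cyclohexane and γ-lactone (step 1) → lactol (step 2) → oxepane, then oxirane (step 5; the five-membered O-ring is expanded by C2 and C3).

Key step: step 5

Assumption: (E)-homogeranic acid is treated as purchasable, and the antipode of the step-1 catalyst that gives the (5S)-bromide is used (both antipodes derive from commercial BINOL).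

## Route

Step 1
Reactants: 1 (3E)-4,8-dimethylnona-3,7-dienoic acid (homogeranic acid)
Product: 2 (3aS,5S,7aS)-5-bromo-4,4,7a-trimethylhexahydro-1-benzofuran-2(3H)-one
Conditions: DBDMH (0.55 equiv), chiral 3,3'-diaryl-BINOL N-triflyl thiophosphoramide (10 mol %), toluene/CH2Cl2, −78 → −40 °C; recrystallisation
Reagents that add atoms: 1,3-dibromo-5,5-dimethylhydantoin CC1(C)N(Br)C(=O)N(Br)C1=O
Why: Catalytic enantioselective bromonium-induced polyene cyclisation: Br+ is delivered to one face of the terminal alkene, the (E)-3,4-alkene attacks through a chair and the carboxyl oxygen traps the tertiary cation anti, so the catalyst sets C5 and the chair relays it to C3a and C7a (Br equatorial, trans ring fusion).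

Step 2
Reactants: 2 (3aS,5S,7aS)-5-bromo-4,4,7a-trimethylhexahydro-1-benzofuran-2(3H)-one
Product: 3 (3aS,5S,7aS)-5-bromo-4,4,7a-trimethyloctahydro-1-benzofuran-2-ol (lactol; anomer mixture)
Conditions: DIBAL-H (1.1 equiv), CH2Cl2, −78 °C; aq. Rochelle salt
Reagents that add atoms: none
Why: Partial reduction of a γ-lactone with DIBAL-H at −78 °C stops at the aluminium hemiacetal, which gives the lactol on work-up; the equatorial secondary bromide and all stereocentres are untouched.

Step 3
Reactants: 4 but-3-yn-2-ol (racemic)
Product: 5 4-bromobut-3-yn-2-ol (racemic)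
Conditions: NBS (1.1 equiv), AgNO3 (10 mol %), acetone, rt
Reagents that add atoms: N-bromosuccinimide O=C1CCC(=O)N1Br
Why: Silver-catalysed electrophilic bromination of the terminal alkyne C–H (via the silver acetylide) is a standard route to 1-bromoalkynes and leaves the secondary alcohol alone; the carbinol centre is racemic and is erased in step 5.

Step 4
Reactants: 5 4-bromobut-3-yn-2-ol
Product: 7 (4-bromobut-3-yn-2-yl)dimethylsulfonium trifluoromethanesulfonate, via propargylic triflate 6 (not isolated)
Conditions: Tf2O (1.05 equiv), 2,6-lutidine (1.1 equiv), CH2Cl2, −78 °C; then Me2S (3 equiv), −78 → 0 °C; Et2O trituration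
Reagents that add atoms: trifluoromethanesulfonic anhydride O=S(=O)(OS(=O)(=O)C(F)(F)F)C(F)(F)F; dimethyl sulfide CSC
Why: O-Triflation followed by SN2 S-alkylation of dimethyl sulfide by the propargylic triflate is the standard preparation of sulfonium triflates, and the non-nucleophilic counter-ion is what the ylide chemistry of step 5 needs.

Step 5
Reactants: 3 (3aS,5S,7aS)-5-bromo-4,4,7a-trimethyloctahydro-1-benzofuran-2-ol; 7 (4-bromobut-3-yn-2-yl)dimethylsulfonium trifluoromethanesulfonate
Product: 11 (2E,3R,4R,5aS,7S,9aS)-7-bromo-2-(bromomethylidene)-3,4-epoxy-3,6,6,9a-tetramethyldecahydro-1-benzoxepine, via allenylsulfonium salt 8 (not isolated), via sulfonium ylide 9 (not isolated), via betaine 10 (not isolated)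
Conditions: NaH (1.05 equiv), THF, 0 °C; then 7 (1.3 equiv) in CH2Cl2, −40 → 0 °C
Reagents that add atoms: none
Why: Proposed new method: the alkoxide base isomerises 7 to the allenylsulfonium salt 8, the tertiary alkoxide of the ring-opened (hydroxy-aldehyde) tautomer of 3 adds to the central allene carbon in the plane of the CHBr terminus and anti to Br, which gives the (E)-bromo enol ether and the 2-alkoxyallyl sulfonium ylide 9, whose carbon C3 attacks the aldehyde carbon C4 (7-exo-trig closure of the oxepane through the C3–C4 bond) before the alkoxide of betaine 10 displaces Me2S with inversion at C3 (3-exo-tet closure of the oxirane). The closest known reaction type is the annulation of amino- and hydroxy-carbonyl compounds, cyclic hemiaminals included, with vinyl- and prop-2-ynylsulfonium salts to epoxide-fused five- to seven-membered heterocycles; new are the lactol-derived tertiary alkoxide and the 1-methyl-3-bromo substitution of the allene. The cis ring fusion of the oxirane (C3 relative to C4) is enforced by the ring, because only the betaine with O− anti to S+ can close and the other one should return to 9. The face relative to the core (3R,4R) is set by the trans-fused chair: in the exo transition state the planar ylide swings away from the axial C5a–H and keeps Me2S+ syn to O1 (away from the cis vinylic Br), so the leaving group sits on the convex face and the oxygen arrives on the concave face syn to C5a–H. The step needs the tertiary alkoxide to win over the more abundant lactolate, which is expected from Curtin–Hammett funnelling: O-addition to 8 is reversible (E1cB loss of the weakly basic lactolate), and only the ring-opened adduct has an internal aldehyde that consumes the ylide irreversibly.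

## Compound list

1 | (3E)-4,8-dimethylnona-3,7-dienoic acid (homogeranic acid) | CC(C)=CCC/C(C)=C/CC(=O)O | starting material
2 | (3aS,5S,7aS)-5-bromo-4,4,7a-trimethylhexahydro-1-benzofuran-2(3H)-one | CC1(C)[C@@H](Br)CC[C@]2(C)OC(=O)C[C@@H]12 | intermediate
3 | (3aS,5S,7aS)-5-bromo-4,4,7a-trimethyloctahydro-1-benzofuran-2-ol (anomer mixture) | CC1(C)[C@@H](Br)CC[C@]2(C)OC(O)C[C@@H]12 | intermediate
4 | but-3-yn-2-ol (racemic) | CC(O)C#C | starting material
5 | 4-bromobut-3-yn-2-ol (racemic) | CC(O)C#CBr | intermediate
6 | 4-bromobut-3-yn-2-yl trifluoromethanesulfonate (racemic) | CC(OS(=O)(=O)C(F)(F)F)C#CBr | intermediate (not isolated)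
7 | (4-bromobut-3-yn-2-yl)dimethylsulfonium trifluoromethanesulfonate (racemic) | CC(C#CBr)[S+](C)C.[O-]S(=O)(=O)C(F)(F)F | intermediate
8 | (4-bromobuta-2,3-dien-2-yl)dimethylsulfonium trifluoromethanesulfonate (racemic allene) | CC(=C=CBr)[S+](C)C.[O-]S(=O)(=O)C(F)(F)F | intermediate (not isolated)
9 | sulfonium ylide: (E)-1-bromo-2-{[(1S,2S,4S)-4-bromo-1,3,3-trimethyl-2-(2-oxoethyl)cyclohexyl]oxy}but-1-en-3-ylide of dimethylsulfonium | CC1(C)[C@@H](Br)CC[C@](C)(O/C(=C/Br)[C-](C)[S+](C)C)[C@H]1CC=O | intermediate (not isolated)
10 | betaine: oxepane closed at C3–C4, C4–O− on the concave face, C3–SMe2+ on the convex face | CC1(C)[C@@H](Br)CC[C@]2(C)O/C(=C/Br)[C@@](C)([S+](C)C)[C@H]([O-])C[C@@H]12 | intermediate (not isolated)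
11 | (2E,3R,4R,5aS,7S,9aS)-7-bromo-2-(bromomethylidene)-3,4-epoxy-3,6,6,9a-tetramethyldecahydro-1-benzoxepine | CC1(C)[C@@H](Br)CC[C@]2(C)O/C(=C/Br)[C@]3(C)O[C@@H]3C[C@@H]12 | target

## Step count and risks

Total step count: 5. Longest linear sequence: 3 steps (1 → 2 → 3 → 11; the reagent branch 4 → 5 → 7 → 11 is also 3).

**Risk 1, step 5 (Proposed new method).** Several processes may compete:
- irreversible O-alkenylation at the hemiacetal oxygen instead of the ring-opened tertiary alkoxide;
- addition of the un-isomerised propargylic ylide of 7 to the aldehyde;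
- proton transfer within the ylide followed by a [2,3]-shift;
- loss of facial control in the C3–C4 bond formation, or of E/Z control by rotation in the allyl ylide.

Fallback, from 3 back to 11, with the same bonds made one at a time by known reactions. Wittig methylenation of 3 (Ph3P=CH2, THF) should give the allyl carbinol F1. Acylation of its lithium alkoxide with methacryloyl chloride should give the methacrylate F2. Ring-closing metathesis (second-generation Ru benzylidene catalyst, toluene, 80 °C, high dilution) should close the oxepane at C3=C4 to the unsaturated lactone F3. Because an external oxidant would attack the convex face, the oxirane would be placed on the concave face through the bromohydrin F4 (NBS, aq. THF: Br+ from the convex face at C3, water anti at C4). Closure with K2CO3 should give the glycidic lactone F5. Dibromomethylenation of the lactone carbonyl (CBr4, PPh3, toluene, reflux) should give the dibromo enol ether F6. Pd(PPh3)4/Bu3SnH hydrogenolysis of the less hindered C–Br bond (the one syn to O1) should leave the (E)-bromide 11.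

**Risk 2, step 1.** Enantiocontrol may erode through uncatalysed bromonium transfer, disturbance of catalyst–Br+ binding by the free carboxylic acid, or competing 5-endo bromolactonisation at the 3,4-alkene.

Fallback, from 1 back to 2. The cyclisation would be run racemically with bromodiethylsulfonium bromopentachloroantimonate (MeNO2, −25 °C), which should give 2 together with its enantiomer, ent-bromolactone F7. Ring-opening of the mixture with (S)-1-phenylethylamine/AlMe3 should give the diastereomeric hydroxy amide F8 (from 2) and hydroxy amide F9 (from F7), to be separated by chromatography or crystallisation. Acid-mediated relactonisation of F8 (p-TsOH, toluene, 60 °C) should return enantiopure 2.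

**Risk 3, step 4.** The secondary propargylic triflate may ionise or eliminate before S-alkylation, or Me2S may attack the alkynyl bromide (bromophilic attack).

Fallback, from 4 back to 7, with sulfur introduced as thiolate and bromine last. Mesylation of 4 (MsCl, Et3N) should give the mesylate F10. SN2 displacement with NaSMe should give the sulfide F11. S-Methylation with MeOTf should give the sulfonium triflate F12. AgNO3-catalysed NBS bromination of the alkyne C–H should then give 7.

## Further compounds

F1 | step 5 | (1S,2S,4S)-4-bromo-1,3,3-trimethyl-2-(prop-2-en-1-yl)cyclohexan-1-ol | CC1(C)[C@@H](Br)CC[C@](C)(O)[C@H]1CC=C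
F2 | step 5 | (1S,2S,4S)-4-bromo-1,3,3-trimethyl-2-(prop-2-en-1-yl)cyclohexyl 2-methylprop-2-enoate | CC1(C)[C@@H](Br)CC[C@](C)(OC(=O)C(C)=C)[C@H]1CC=C
F3 | step 5 | (5aS,7S,9aS)-7-bromo-3,6,6,9a-tetramethyl-5a,6,7,8,9,9a-hexahydro-1-benzoxepin-2(5H)-one | CC1(C)[C@@H](Br)CC[C@]2(C)OC(=O)C(C)=CC[C@@H]12
F4 | step 5 | (5aS,7S,9aS)-3,7-dibromo-4-hydroxy-3,6,6,9a-tetramethyloctahydro-1-benzoxepin-2(3H)-one (3-Br on the convex face, 4-OH on the concave face) | CC1(C)[C@@H](Br)CC[C@]2(C)OC(=O)[C@@](C)(Br)[C@H](O)C[C@@H]12
F5 | step 5 | (3R,4R,5aS,7S,9aS)-7-bromo-3,4-epoxy-3,6,6,9a-tetramethyloctahydro-1-benzoxepin-2(3H)-one | CC1(C)[C@@H](Br)CC[C@]2(C)OC(=O)[C@]3(C)O[C@@H]3C[C@@H]12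
F6 | step 5 | (3R,4R,5aS,7S,9aS)-7-bromo-2-(dibromomethylidene)-3,4-epoxy-3,6,6,9a-tetramethyldecahydro-1-benzoxepine | CC1(C)[C@@H](Br)CC[C@]2(C)OC(=C(Br)Br)[C@]3(C)O[C@@H]3C[C@@H]12
F7 | step 1 | (3aR,5R,7aR)-5-bromo-4,4,7a-trimethylhexahydro-1-benzofuran-2(3H)-one | CC1(C)[C@H](Br)CC[C@@]2(C)OC(=O)C[C@H]12
F8 | step 1 | 2-[(1S,3S,6S)-3-bromo-6-hydroxy-2,2,6-trimethylcyclohexyl]-N-[(1S)-1-phenylethyl]acetamide | CC1(C)[C@@H](Br)CC[C@](C)(O)[C@H]1CC(=O)N[C@@H](C)c1ccccc1
F9 | step 1 | 2-[(1R,3R,6R)-3-bromo-6-hydroxy-2,2,6-trimethylcyclohexyl]-N-[(1S)-1-phenylethyl]acetamide | CC1(C)[C@H](Br)CC[C@@](C)(O)[C@@H]1CC(=O)N[C@@H](C)c1ccccc1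
F10 | step 4 | but-3-yn-2-yl methanesulfonate (racemic) | CC(OS(C)(=O)=O)C#C
F11 | step 4 | 3-(methylsulfanyl)but-1-yne (racemic) | CC(SC)C#C
F12 | step 4 | (but-3-yn-2-yl)dimethylsulfonium trifluoromethanesulfonate (racemic) | CC(C#C)[S+](C)C.[O-]S(=O)(=O)C(F)(F)F
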